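**Retrosynthetic overview**

1. Target 12 ⇐ desilylation of 11 ⇐ (key step) oxidative one-carbon ring expansion of the racemic cyclopropane-fused benzofuran 10, ended by an enantioconvergent hydrogen-atom transfer at C2.
2. Enabling feature: the strained transannular C2–C4 bond of the cyclopropane (C2, C3, C4) fused to the five-membered O1–C2–C4–C4a–C8a ring; O1 and the 2-aryl group steer its cleavage to a C2 radical, and the free C5 phenol on the A ring is the oxidation handle.
3. 10 ⇐ aromatic Claisen rearrangement (prenyl to C6, unveils the C5 phenol) ⇐ O-(1,1-dimethylallyl) ether 9 ⇐ phenol 7 ⇐ Simmons–Smith cyclopropanation of the 2-aryl-3-silyloxybenzofuran 5.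
4. 5 ⇐ Pd α-arylation and O-silylation of 4-hydroxy-6-methoxybenzofuran-3(2H)-one 2 with aryl bromide 3 ⇐ selective O-methylation of 1.
5. Ring order: the benzofuranone ring is present in 1; the cyclopropane is added in step 3; the pyranone ring arises in step 5 by ring expansion (five to six).

Key step: step 5

Remark: compounds 4, 6, 7, 9 and 10 are racemates (the cis ring fusion fixes the relative configuration of the cyclopropanes), the only stereocentre of the target is created in step 5, and carbonate 8 is taken as a commercial reagent.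

Step 1
Reactants: 1 4,6-dihydroxybenzofuran-3(2H)-one
Product: 2 4-hydroxy-6-methoxybenzofuran-3(2H)-one
Conditions: MeI (1.05 equiv), K2CO3 (1.0 equiv), acetone, rt
Reagents that add atoms: iodomethane, CI
Why: Williamson methylation should occur at the 6-OH, which is para to the ketone (vinylogous acid) and the most acidic site, while the 4-OH is peri to the carbonyl, hydrogen-bonded and less nucleophilic.

Step 2
Reactants: 2 4-hydroxy-6-methoxybenzofuran-3(2H)-one; 3 (4-bromophenoxy)triisopropylsilane
Product: 5 6-methoxy-3,4-bis(triethylsilyloxy)-2-[4-(triisopropylsilyloxy)phenyl]benzofuran, via 2-arylbenzofuranone 4 (not isolated)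
Conditions: Pd(dba)2 (2 mol %), XPhos (4 mol %), NaHMDS (3.1 equiv), PhMe, 60 °C; then TESCl (2.5 equiv), 0 °C → rt
Reagents that add atoms: chlorotriethylsilane, CC[Si](Cl)(CC)CC
Why: Buchwald–Hartwig-type Pd-catalysed α-arylation of the ketone enolate should stop at monoarylation because the product enolate is hindered and stabilised, and O-silylation of the resulting phenoxide/enolate dianion gives the aromatic benzofuran without isolation of the air-sensitive 2-aryl ketone.

Step 3
Reactants: 5 6-methoxy-3,4-bis(triethylsilyloxy)-2-[4-(triisopropylsilyloxy)phenyl]benzofuran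
Product: 7 rac-4-methoxy-6b-(triethylsilyloxy)-1a-[4-(triisopropylsilyloxy)phenyl]-1a,6b-dihydro-1H-cyclopropa[b]benzofuran-6-ol, via bis(triethylsilyl) cyclopropane 6 (not isolated)
Conditions: Et2Zn, CH2I2, CH2Cl2, 0 °C → rt; pyridine quench; then K2CO3 (cat.), MeOH, 0 °C
Reagents that add atoms: diiodomethane, ICI
Why: Simmons–Smith cyclopropanation (Furukawa modification) of the electron-rich silyl enol ether C2=C3 bond should give the cis-fused silyloxycyclopropane as a racemate (the two new stereocentres are fixed relative to each other by the ring fusion), and mild methanolysis should cleave only the aryl triethylsilyl ether, which is far more labile than the aryl TIPS ether and the tertiary cyclopropyl TES ether.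

Step 4
Reactants: 7 rac-4-methoxy-6b-(triethylsilyloxy)-1a-[4-(triisopropylsilyloxy)phenyl]-1a,6b-dihydro-1H-cyclopropa[b]benzofuran-6-ol; 8 tert-butyl (2-methylbut-3-en-2-yl) carbonate
Product: 10 rac-4-methoxy-5-(3-methylbut-2-en-1-yl)-6b-(triethylsilyloxy)-1a-[4-(triisopropylsilyloxy)phenyl]-1a,6b-dihydro-1H-cyclopropa[b]benzofuran-6-ol, via 1,1-dimethylallyl aryl ether 9 (not isolated)
Conditions: Pd(PPh3)4 (5 mol %), THF, 0 °C → rt; silica plug; then PhMe, 110 °C
Reagents that add atoms: none
Why: Tsuji–Trost O-allylation of the phenoxide at the more substituted terminus of the π-(1,1-dimethylallyl)palladium complex should give the tertiary ether, whose aromatic Claisen rearrangement ([3,3], then tautomerisation) can reach only the one free ortho carbon and so places a normal prenyl group between OH and OMe while unveiling the phenol needed in step 5; no stereocentre is affected.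

Step 5
Reactants: 10 rac-4-methoxy-5-(3-methylbut-2-en-1-yl)-6b-(triethylsilyloxy)-1a-[4-(triisopropylsilyloxy)phenyl]-1a,6b-dihydro-1H-cyclopropa[b]benzofuran-6-ol
Product: 11 (2S)-5-hydroxy-7-methoxy-6-(3-methylbut-2-en-1-yl)-2-[4-(triisopropylsilyloxy)phenyl]chroman-4-one
Conditions: [Ir(dF(CF3)ppy)2(bpy)]PF6 (2 mol %), chiral thiol (cysteine-peptide or axially chiral arenethiol, 10 mol %), Bu4N[(PhO)2PO2] (10 mol %), MeOH (5 equiv), THF, blue LEDs, 0 °C, degassed
Reagents that add atoms: none
Why: Proposed new method: excited Ir(III) with the phosphate base should oxidise the free C5 phenol (flavanone numbering) by proton-coupled electron transfer, and the phenoxyl radical, with spin density at C4a, should open the cyclopropane at the transannular C2–C4 bond (cyclopropylcarbinyl-type β-scission), after which O-to-O silyl shift and methanolysis restore the arene and leave the C4 ketone and a C2 radical that takes a hydrogen atom from the thiol, the thiyl radical being returned by Ir(II) and a proton. The closest known reaction types are the photoinduced-electron-transfer and Fe(III)-mediated (Saegusa–Ito) ring expansions of bicyclic cyclopropyl silyl ethers through β-keto radicals, the photoredox/thiol redox-neutral ring opening of cyclic alcohols, and peptide-thiol hydrogen-atom transfer in light-driven deracemisation. No σ-bond is formed to close a ring: the pyranone ring arises from the five-membered O1–C2–C4–C4a–C8a ring by loss of the C2–C4 bond, so that C3 becomes a ring member (five to six). The only stereocentre, C2, is created from a planar radical, so both enantiomers of 10 converge, and it is controlled by the chiral thiol, which has to deliver hydrogen to the Re face (O1 > C1′ > C3) for 2S. The step needs cleavage of the internal and not the external cyclopropane bond, which O1 and the 4-silyloxyphenyl group secure by stabilising the tertiary benzylic α-oxy radical at C2, and it needs fast reduction of the thiyl radical by Ir(II) so that the weak C2–H bond of the product is not re-abstracted. The trisubstituted prenyl alkene should survive because thiyl addition to it is reversible.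

Step 6
Reactants: 11 (2S)-5-hydroxy-7-methoxy-6-(3-methylbut-2-en-1-yl)-2-[4-(triisopropylsilyloxy)phenyl]chroman-4-one
Product: 12 (2S)-5-hydroxy-2-(4-hydroxyphenyl)-7-methoxy-6-(3-methylbut-2-en-1-yl)chroman-4-one
Conditions: TBAF (1.2 equiv), AcOH (1.5 equiv), THF, 0 °C
Reagents that add atoms: none
Why: Fluoride cleavage of the aryl silyl ether buffered with acetic acid should release the phenol without base-induced retro-oxa-Michael ring opening, so the C2 configuration is kept.

**Compound list**

1 | 4,6-dihydroxybenzofuran-3(2H)-one | O=C1COc2cc(O)cc(O)c12 | starting material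
2 | 4-hydroxy-6-methoxybenzofuran-3(2H)-one | O=C1COc2cc(OC)cc(O)c12 | intermediate
3 | (4-bromophenoxy)triisopropylsilane | CC(C)[Si](Oc1ccc(Br)cc1)(C(C)C)C(C)C | starting material
4 | rac-4-hydroxy-6-methoxy-2-[4-(triisopropylsilyloxy)phenyl]benzofuran-3(2H)-one (formed as its disodium salt, not isolated) | O=C1C(c2ccc(O[Si](C(C)C)(C(C)C)C(C)C)cc2)Oc2cc(OC)cc(O)c12 | intermediate
5 | 6-methoxy-3,4-bis(triethylsilyloxy)-2-[4-(triisopropylsilyloxy)phenyl]benzofuran | COc1cc(O[Si](CC)(CC)CC)c2c(O[Si](CC)(CC)CC)c(-c3ccc(O[Si](C(C)C)(C(C)C)C(C)C)cc3)oc2c1 | intermediate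
6 | rac-4-methoxy-6,6b-bis(triethylsilyloxy)-1a-[4-(triisopropylsilyloxy)phenyl]-1a,6b-dihydro-1H-cyclopropa[b]benzofuran (cis-fused, not isolated) | COc1cc(O[Si](CC)(CC)CC)c2c(c1)OC3(c4ccc(O[Si](C(C)C)(C(C)C)C(C)C)cc4)CC23O[Si](CC)(CC)CC | intermediate
7 | rac-4-methoxy-6b-(triethylsilyloxy)-1a-[4-(triisopropylsilyloxy)phenyl]-1a,6b-dihydro-1H-cyclopropa[b]benzofuran-6-ol (cis-fused) | COc1cc(O)c2c(c1)OC3(c4ccc(O[Si](C(C)C)(C(C)C)C(C)C)cc4)CC23O[Si](CC)(CC)CC | intermediate
8 | tert-butyl (2-methylbut-3-en-2-yl) carbonate | CC(C)(C)OC(=O)OC(C)(C)C=C | starting material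
9 | rac-4-methoxy-6-[(2-methylbut-3-en-2-yl)oxy]-6b-(triethylsilyloxy)-1a-[4-(triisopropylsilyloxy)phenyl]-1a,6b-dihydro-1H-cyclopropa[b]benzofuran (not isolated) | COc1cc(OC(C)(C)C=C)c2c(c1)OC3(c4ccc(O[Si](C(C)C)(C(C)C)C(C)C)cc4)CC23O[Si](CC)(CC)CC | intermediate
10 | rac-4-methoxy-5-(3-methylbut-2-en-1-yl)-6b-(triethylsilyloxy)-1a-[4-(triisopropylsilyloxy)phenyl]-1a,6b-dihydro-1H-cyclopropa[b]benzofuran-6-ol (cis-fused) | COc1cc2c(c(O)c1CC=C(C)C)C3(O[Si](CC)(CC)CC)CC3(c4ccc(O[Si](C(C)C)(C(C)C)C(C)C)cc4)O2 | intermediate
11 | (2S)-5-hydroxy-7-methoxy-6-(3-methylbut-2-en-1-yl)-2-[4-(triisopropylsilyloxy)phenyl]chroman-4-one | COc1cc2c(c(O)c1CC=C(C)C)C(=O)C[C@@H](c1ccc(O[Si](C(C)C)(C(C)C)C(C)C)cc1)O2 | intermediate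
12 | (2S)-5-hydroxy-2-(4-hydroxyphenyl)-7-methoxy-6-(3-methylbut-2-en-1-yl)chroman-4-one | COc1cc2c(c(O)c1CC=C(C)C)C(=O)C[C@@H](c1ccc(O)cc1)O2 | target

**Step count and risks**

Total step count: 6. Longest linear sequence: 6 steps (1 → 12).

Steps most likely to fail:

Step 5 (proposed new method). The hydrogen-atom transfer may discriminate poorly between the two faces of the C2 radical, and the ee may erode through reversible abstraction of the product C2–H by thiyl radicals. The fallback sets out from 10. The same photochemical ring opening, run with an achiral hydrogen donor (2,4,6-triisopropylbenzenethiol), should give the racemic flavanone silyl ether F1. A Noyori–Ikariya transfer hydrogenation (RuCl(p-cymene)(TsDPEN), in the antipode that reduces the (2R)-ketone, HCO2H/Et3N) run past half conversion should turn the (2R)-enantiomer into the cis-flavan-4-ol F2 and leave the (2S)-ketone, which is 11. The route is rejoined at 11, at the cost of at most half the material.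

Step 3. Carbenoid transfer to the hindered, tetrasubstituted enol ether may be slow, and zinc iodide may open the donor-substituted cyclopropane by Lewis-acid catalysis. The fallback sets out from 4, the disodium salt in the flask of step 2. Instead of being silylated it is C-alkylated with (iodomethyl)tributylstannane to the β-stannyl ketone F3. TiCl4 in CH2Cl2 at −78 °C should then close the three-membered ring by 1,3-destannylative addition of the C–Sn bond to the activated ketone, giving the cyclopropanol F4. TESOTf and 2,6-lutidine silylate both hydroxyl groups to give 6, where the route is rejoined (methanolysis to 7 as in step 3).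

Step 4. The hindered phenoxide may attack the less substituted allyl terminus, or palladium may isomerise the tertiary ether to the linear prenyl ether; either would send the Claisen rearrangement to a reverse-prenyl product. The fallback sets out from 7. Copper-catalysed propargylic etherification (3-chloro-3-methylbut-1-yne, DBU, cat. CuCl2, MeCN, 0 °C) should give the 1,1-dimethylpropargyl ether F5. Semihydrogenation over Lindlar catalyst with quinoline gives 9 free of palladium(0), where the route is rejoined (thermal Claisen rearrangement to 10 as in step 4).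

**Further compounds**

F1 | step 5 | rac-5-hydroxy-7-methoxy-6-(3-methylbut-2-en-1-yl)-2-[4-(triisopropylsilyloxy)phenyl]chroman-4-one | COc1cc2c(c(O)c1CC=C(C)C)C(=O)CC(c1ccc(O[Si](C(C)C)(C(C)C)C(C)C)cc1)O2
F2 | step 5 | (2R,4R)-7-methoxy-6-(3-methylbut-2-en-1-yl)-2-[4-(triisopropylsilyloxy)phenyl]chromane-4,5-diol | COc1cc2c(c(O)c1CC=C(C)C)[C@H](O)C[C@H](c1ccc(O[Si](C(C)C)(C(C)C)C(C)C)cc1)O2
F3 | step 3 | rac-4-hydroxy-6-methoxy-2-[(tributylstannyl)methyl]-2-[4-(triisopropylsilyloxy)phenyl]benzofuran-3(2H)-one | O=C1C(C[Sn](CCCC)(CCCC)CCCC)(c2ccc(O[Si](C(C)C)(C(C)C)C(C)C)cc2)Oc2cc(OC)cc(O)c12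
F4 | step 3 | rac-4-methoxy-1a-[4-(triisopropylsilyloxy)phenyl]-1a,6b-dihydro-1H-cyclopropa[b]benzofuran-6,6b-diol | COc1cc(O)c2c(c1)OC3(c4ccc(O[Si](C(C)C)(C(C)C)C(C)C)cc4)CC23O
F5 | step 4 | rac-4-methoxy-6-[(2-methylbut-3-yn-2-yl)oxy]-6b-(triethylsilyloxy)-1a-[4-(triisopropylsilyloxy)phenyl]-1a,6b-dihydro-1H-cyclopropa[b]benzofuran | COc1cc(OC(C)(C)C#C)c2c(c1)OC3(c4ccc(O[Si](C(C)C)(C(C)C)C(C)C)cc4)CC23O[Si](CC)(CC)CC
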